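**Strategy.** Everything rests on disconnecting the C6–C1 bond of the spiro[5.5]undecane (ring B = C1–C5, spiro C6, ring A = C7–C11). The key step exploits the fact that spiro C6 sits between C11 (CMe2) and C7 (C(Me)O) in ring A and carries ring B as a C1H=C2H arm and a C5H2–C4H2 arm. A tertiary C6 radical, generated by hydrogen-atom transfer to an exocyclic alkene, closes ring B onto a terminal ynone. One operation delivers the quaternary stereocentre, the ring and the C1=C2–C3=O enone. The precursor is a cyclohexylidene, C6=CH–CH2–CO–C≡CH, whose cis-7,9-diol is tied as an acetonide.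

Key step: step 11

Remarks on the chemistry (one line each):
- The three-carbon unit is introduced as a silyl ether rather than as an aldehyde acetal, because acid release of an aldehyde acetal would not spare the acetonide.
- Compounds 12–14, 16 and 17 are expected as mixtures of alkene isomers and are drawn E; step 11 erases this geometry.
- The carbinol centres made in steps 5 and 9 are not controlled, are drawn without descriptor, and are removed in steps 6 and 10.
- Assumption: the two reductases of step 1 are used as commercial or recombinant preparations.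

**Step 1**
Reactants: 1 ketoisophorone
Product: 3 (4R,6R)-4-hydroxy-2,2,6-trimethylcyclohexanone (actinol), via (6R)-levodione 2 (not isolated)
Conditions: ene-reductase (OYE2), then levodione reductase; NAD(P)+ cat., glucose, glucose dehydrogenase, phosphate buffer pH 7, 30 °C
Reagents that add atoms: none
Why: Biocatalytic cascade in which the ene-reductase saturates the C=C bond and the levodione reductase reduces the unhindered C4 carbonyl from one face, setting the 4R carbinol by enzyme control (C6 is erased in step 2, so only C4 matters).

**Step 2**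
Reactants: 3 actinol
Product: 4 bis-TMS derivative of 3 (C4 TMS ether and C1=C6 TMS enol ether, C4 configuration unchanged)
Conditions: TMSOTf, Et3N, CH2Cl2, 0 °C to rt
Reagents that add atoms: trimethylsilyl triflate, C[Si](C)(C)OS(=O)(=O)C(F)(F)F
Why: Soft enolisation and silylation; C6–H is the only α-hydrogen, so a single tetrasubstituted silyl enol ether should form while the C4 hydroxyl is capped.

**Step 3**
Reactants: 4 bis-TMS enol ether
Product: 6 (4S,6S)-4,6-dihydroxy-2,2,6-trimethylcyclohexanone (cis-diol), via bis-TMS α-silyloxy ketone 5 (not isolated)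
Conditions: mCPBA, NaHCO3, CH2Cl2, −20 °C; then citric acid, MeOH, rt
Reagents that add atoms: mCPBA, OOC(=O)c1cccc(Cl)c1
Why: Rubottom oxidation; in the half-chair with the C4 silyloxy group equatorial the peracid should attack anti to the pseudoaxial C2 methyl, which is the face of the C4 oxygen, so the new tertiary C6–O centre is set cis to C4–O by substrate control.

**Step 4**
Reactants: 6 cis-diol ketone; 7 2,2-dimethoxypropane
Product: 8 (4S,6S)-4,6-(isopropylidenedioxy)-2,2,6-trimethylcyclohexanone (bridged acetonide)
Conditions: CSA cat., acetone, rt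
Reagents that add atoms: 2,2-dimethoxypropane 7, COC(C)(C)OC
Why: Acetal exchange; only a cis-1,3-diol can bridge, so the step protects the diol and removes any trans isomer without touching a stereocentre.

**Step 5**
Reactants: 8 acetonide ketone; 9 (3-bromopropoxy)(tert-butyl)dimethylsilane
Product: 11 tertiary alcohol, 1-[3-(tert-butyldimethylsilyloxy)propyl]-(4S,6S)-4,6-(isopropylidenedioxy)-2,2,6-trimethylcyclohexan-1-ol, via Grignard reagent 10 (not isolated)
Conditions: 9, Mg, THF, 25 °C; anhydrous CeCl3, THF, −78 °C; then 8, −78 to 0 °C; aq. NH4Cl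
Reagents that add atoms: (3-bromopropoxy)(tert-butyl)dimethylsilane 9, BrCCCO[Si](C)(C)C(C)(C)C
Why: Organocerium 1,2-addition (Imamoto type); the ketone has no α-hydrogen and the cerium reagent should add to the crowded carbonyl with little β-hydride reduction.

**Step 6**
Reactants: 11 tertiary alcohol
Product: 12 tert-butyl{3-[(4S,6S)-4,6-(isopropylidenedioxy)-2,2,6-trimethylcyclohexylidene]propoxy}dimethylsilane
Conditions: SOCl2, pyridine, CH2Cl2, −40 to 0 °C
Reagents that add atoms: none
Why: Dehydration through the chlorosulfite with pyridine as base (E2); both ring neighbours are quaternary, so the only β-hydrogens are on the side-chain CH2 and the exocyclic alkene is the only alkene possible.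

**Step 7**
Reactants: 12 silyl ether
Product: 13 3-[(4S,6S)-4,6-(isopropylidenedioxy)-2,2,6-trimethylcyclohexylidene]propan-1-ol
Conditions: TBAF, THF, 0 °C to rt
Reagents that add atoms: none
Why: Fluoride desilylation of a primary TBS ether; acetonide and alkene are inert to fluoride.

**Step 8**
Reactants: 13 homoallylic alcohol
Product: 14 3-[(4S,6S)-4,6-(isopropylidenedioxy)-2,2,6-trimethylcyclohexylidene]propanal
Conditions: Dess–Martin periodinane, NaHCO3, CH2Cl2, 0 °C; used at once
Reagents that add atoms: none
Why: Dess–Martin oxidation under buffered conditions should give the β,γ-unsaturated aldehyde without double-bond migration, since conjugation would need protonation at the crowded ring carbon.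

**Step 9**
Reactants: 14 aldehyde; 15 ethynylmagnesium bromide
Product: 16 1-[(4S,6S)-4,6-(isopropylidenedioxy)-2,2,6-trimethylcyclohexylidene]pent-4-yn-3-ol
Conditions: THF, −78 °C; aq. NH4Cl
Reagents that add atoms: ethynylmagnesium bromide 15, C#C[Mg]Br
Why: Grignard 1,2-addition to the aldehyde at low temperature to limit enolisation; the epimers are carried on together because the centre is oxidised next.

**Step 10**
Reactants: 16 propargylic alcohol
Product: 17 1-[(4S,6S)-4,6-(isopropylidenedioxy)-2,2,6-trimethylcyclohexylidene]pent-4-yn-3-one
Conditions: Dess–Martin periodinane, NaHCO3, CH2Cl2, 0 °C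
Reagents that add atoms: none
Why: Dess–Martin oxidation of a propargylic alcohol to the ynone under neutral conditions that tolerate the terminal alkyne and the β,γ-alkene.

**Step 11**
Reactants: 17 ynone
Product: 18 spiro enone, 7,9-O-isopropylidene derivative of (6S,7S,9S)-7,9-dihydroxy-7,11,11-trimethylspiro[5.5]undec-1-en-3-one
Conditions: Fe(acac)3 (0.5 equiv), PhSiH3 (2.5 equiv), iPrOH/THF 1:4, 0.01 M, degassed, 25 to 40 °C
Reagents that add atoms: none
Why: Proposed new method: an iron hydride formed from Fe(acac)3 and the silane should transfer a hydrogen atom to the CH end of the exocyclic alkene, so both alkene isomers give the same tertiary ring radical, which cannot isomerise because both ring neighbours are quaternary. This nucleophilic radical should add to the unsubstituted β-carbon of the ynone in a polarity-matched 6-endo-dig closure of ring B (5-exo-dig would require attack at the substituted α-carbon), after which the α-keto vinyl radical is reduced by Fe(II) and protonated by the alcohol to the enone. The closest known reaction types are iron-catalysed hydrogen-atom-transfer reductive couplings of alkenes with enones that build quaternary carbons, and 6-endo radical cyclisations onto ynones. The one new stereocentre, spiro C6, is controlled by the bridged acetonide, which holds the tertiary C7–O bond and one methyl of C11 on the same face of ring A. The step needs facial selectivity at the planar radical, and these two groups block that face, so the C6–C1 bond should form anti to the tertiary oxygen and leave the CH2CH2 arm cis to it. It also needs the hydride to choose the electron-rich alkene over the ynone, which the polarity preference of metal-hydride hydrogen-atom transfer should secure.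

**Step 12**
Reactants: 18 spiro enone; 19 (bromomethyl)triphenylphosphonium bromide
Product: 21 (E)-bromodiene acetonide, 7,9-O-isopropylidene derivative of (3E,6S,7S,9S)-3-(bromomethylidene)-7,11,11-trimethylspiro[5.5]undec-1-ene-7,9-diol, via bromomethylene ylide 20 (not isolated)
Conditions: 19, NaHMDS, THF, −78 °C; then 18, −78 to 0 °C; chromatography (AgNO3–silica if needed)
Reagents that add atoms: (bromomethyl)triphenylphosphonium bromide 19, BrC[P+](c1ccccc1)(c1ccccc1)c1ccccc1.[Br-]
Why: Wittig olefination of the unhindered enone carbonyl in 1,2-fashion; little geometric control is expected, so both isomers should form and the E isomer (Br on the C4H2 side) is isolated by chromatography, with further chances to separate at 22 and 23.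

**Step 13**
Reactants: 21 bromodiene acetonide
Product: 22 (3E,6S,7S,9S)-3-(bromomethylidene)-7,11,11-trimethylspiro[5.5]undec-1-ene-7,9-diol
Conditions: AcOH/THF/H2O 3:1:1, 40 °C
Reagents that add atoms: none
Why: Mild acid hydrolysis of the strained bridged acetonide; the bromodiene and the tertiary alcohol should survive.

**Step 14**
Reactants: 22 diol
Product: 23 (3E,6S,7S,9R)-9-bromo-3-(bromomethylidene)-7,11,11-trimethylspiro[5.5]undec-1-en-7-ol (target)
Conditions: CBr4, PPh3, CH2Cl2, 0 °C to rt
Reagents that add atoms: carbon tetrabromide, BrC(Br)(Br)Br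
Why: Appel reaction; the secondary C9 alcohol forms the alkoxyphosphonium ion and bromide displaces it by SN2 with inversion (9S to 9R), while the cis tertiary C7 alcohol is too hindered to be activated and cannot attack from the rear.

**Compound list**
1 | ketoisophorone (2,6,6-trimethylcyclohex-2-ene-1,4-dione) | CC1=CC(=O)CC(C)(C)C1=O | starting material
2 | (6R)-levodione, (6R)-2,2,6-trimethylcyclohexane-1,4-dione | CC1(C)CC(=O)C[C@@H](C)C1=O | intermediate
3 | (4R,6R)-4-hydroxy-2,2,6-trimethylcyclohexanone (actinol) | CC1(C)C[C@H](O)C[C@@H](C)C1=O | intermediate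
4 | bis-TMS derivative of 3 (C4 OTMS, C1=C6 TMS enol ether) | CC1(C)C[C@H](O[Si](C)(C)C)CC(C)=C1O[Si](C)(C)C | intermediate
5 | bis-TMS ether of 6 (α-silyloxy ketone) | CC1(C)C[C@H](O[Si](C)(C)C)C[C@](C)(O[Si](C)(C)C)C1=O | intermediate
6 | (4S,6S)-4,6-dihydroxy-2,2,6-trimethylcyclohexanone | CC1(C)C[C@H](O)C[C@](C)(O)C1=O | intermediate
7 | 2,2-dimethoxypropane | COC(C)(C)OC | starting material
8 | (4S,6S)-4,6-(isopropylidenedioxy)-2,2,6-trimethylcyclohexanone | CC1(C)C[C@H]2C[C@](C)(OC(C)(C)O2)C1=O | intermediate
9 | (3-bromopropoxy)(tert-butyl)dimethylsilane | BrCCCO[Si](C)(C)C(C)(C)C | starting material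
10 | 3-(tert-butyldimethylsilyloxy)propylmagnesium bromide | Br[Mg]CCCO[Si](C)(C)C(C)(C)C | intermediate
11 | tertiary alcohol from 8 and 10 (carbinol centre undefined) | CC1(C)C[C@H]2C[C@](C)(OC(C)(C)O2)C1(O)CCCO[Si](C)(C)C(C)(C)C | intermediate
12 | cyclohexylidene TBS ether (drawn E) | CC1(C)C[C@H]2C[C@](C)(OC(C)(C)O2)/C1=C/CCO[Si](C)(C)C(C)(C)C | intermediate
13 | cyclohexylidene propanol (drawn E) | CC1(C)C[C@H]2C[C@](C)(OC(C)(C)O2)/C1=C/CCO | intermediate
14 | cyclohexylidene propanal (drawn E) | CC1(C)C[C@H]2C[C@](C)(OC(C)(C)O2)/C1=C/CC=O | intermediate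
15 | ethynylmagnesium bromide | C#C[Mg]Br | starting material
16 | cyclohexylidene pentynol (drawn E, carbinol undefined) | CC1(C)C[C@H]2C[C@](C)(OC(C)(C)O2)/C1=C/CC(O)C#C | intermediate
17 | 1-[(4S,6S)-4,6-(isopropylidenedioxy)-2,2,6-trimethylcyclohexylidene]pent-4-yn-3-one (drawn E) | CC1(C)C[C@H]3C[C@](C)(OC(C)(C)O3)/C1=C/CC(=O)C#C | intermediate
18 | spiro enone acetonide (6S,7S,9S) | CC1(C)C[C@H]3C[C@](C)(OC(C)(C)O3)[C@@]12C=CC(=O)CC2 | intermediate
19 | (bromomethyl)triphenylphosphonium bromide | BrC[P+](c1ccccc1)(c1ccccc1)c1ccccc1.[Br-] | starting material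
20 | (bromomethylene)triphenylphosphorane | BrC=P(c1ccccc1)(c1ccccc1)c1ccccc1 | intermediate
21 | (E)-bromodiene acetonide | CC1(C)C[C@H]3C[C@](C)(OC(C)(C)O3)[C@@]12C=C/C(=C/Br)CC2 | intermediate
22 | (3E,6S,7S,9S)-3-(bromomethylidene)-7,11,11-trimethylspiro[5.5]undec-1-ene-7,9-diol | CC1(C)C[C@H](O)C[C@](C)(O)[C@@]12C=C/C(=C/Br)CC2 | intermediate
23 | (3E,6S,7S,9R)-9-bromo-3-(bromomethylidene)-7,11,11-trimethylspiro[5.5]undec-1-en-7-ol | CC1(C)C[C@@H](Br)C[C@](C)(O)[C@@]12C=C/C(=C/Br)CC2 | target

**Step count and risk**
Total steps: 14. Longest linear sequence: 14 (from ketoisophorone 1).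

Steps most likely to fail:

1. Step 11 (proposed new method). The tertiary radical may be reduced before it cyclises, the ynone may be consumed by the hydride or by alcohol addition, or the facial selectivity at the planar radical may be poor. Fallback with known chemistry, setting out from aldehyde 14 and returning at 18: vinylmagnesium bromide (THF, −78 °C) should give the allylic alcohol F1, and Dess–Martin oxidation the vinyl ketone F2. The established hydrogen-atom-transfer reductive alkene–enone coupling (Fe(acac)3, PhSiH3, EtOH), run intramolecularly, should then close ring B 6-endo-trig to the spiro ketone F3, in which C6 is not yet stereogenic. Desymmetrising enolisation with a chiral lithium amide (lithium bis(1-phenylethyl)amide, TMSCl, THF, −100 °C) should give the TMS enol ether F4 on the arm anti to the tertiary oxygen; the enantiomer of the base is chosen for that arm. Saegusa–Ito dehydrogenation (Pd(OAc)2, MeCN) then gives 18.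

2. Step 5. The crowded carbonyl may be reduced by β-hydride transfer from the alkyl metal, or not be attacked at all. Fallback from ketone 8, returning at 11: the lithium acetylide of tert-butyldimethyl(prop-2-yn-1-yloxy)silane (n-BuLi, THF, −78 °C), a slim sp nucleophile without β-hydrogens, should add to give the propargylic tertiary alcohol F5. Hydrogenation (H2, Pt/C, EtOAc) saturates the triple bond to 11.

3. Step 14. E2 elimination from the alkoxyphosphonium ion to a ring-A alkene may outrun substitution. Fallback from diol 22, returning at 23: selective sulfonylation of the secondary alcohol (chloromethanesulfonyl chloride, pyridine, 0 °C) should give the isolated chloromethanesulfonate F6. A separate SN2 displacement with LiBr (THF, 50 °C) then gives 23 with inversion.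

**Further compounds**
F1 | step 11 | 1-[(4S,6S)-4,6-(isopropylidenedioxy)-2,2,6-trimethylcyclohexylidene]pent-4-en-3-ol | CC1(C)C[C@H]3C[C@](C)(OC(C)(C)O3)/C1=C/CC(O)C=C
F2 | step 11 | 1-[(4S,6S)-4,6-(isopropylidenedioxy)-2,2,6-trimethylcyclohexylidene]pent-4-en-3-one | CC1(C)C[C@H]3C[C@](C)(OC(C)(C)O3)/C1=C/CC(=O)C=C
F3 | step 11 | 7,9-O-isopropylidene derivative of (7S,9S)-7,9-dihydroxy-7,11,11-trimethylspiro[5.5]undecan-3-one | CC1(C)C[C@H]3C[C@](C)(OC(C)(C)O3)C12CCC(=O)CC2
F4 | step 11 | TMS enol ether of F3 on the arm anti to the tertiary oxygen | CC1(C)C[C@H]3C[C@](C)(OC(C)(C)O3)[C@@]12CC=C(O[Si](C)(C)C)CC2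
F5 | step 5 | 1-[3-(tert-butyldimethylsilyloxy)prop-1-ynyl]-(4S,6S)-4,6-(isopropylidenedioxy)-2,2,6-trimethylcyclohexan-1-ol | CC1(C)C[C@H]2C[C@](C)(OC(C)(C)O2)C1(O)C#CCO[Si](C)(C)C(C)(C)C
F6 | step 14 | 9-O-chloromethanesulfonate of diol 22 | CC1(C)C[C@H](OS(=O)(=O)CCl)C[C@](C)(O)[C@@]12C=C/C(=C/Br)CC2
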